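## Retrosynthetic overview
1. Feature: ring A (C3a, C4, C5, C6, C7, C7a) carries oxygen on the neighbouring carbons C7a (O1) and C7 (OMe), carbon on C3a and C5, and hydrogen on C4 and C6. C7a is tied back to C3a by the chain O1–C2–C3. A 2,4-disubstituted furan leaves exactly this pattern when it rearranges with a tethered ethynyl ether.
2. Target ⇒ (E)-alkene by Horner–Wadsworth–Emmons reaction of the ring A 5-carbaldehyde with a 3,5-bis(silyloxy)benzylphosphonate. The aldehyde comes from the 7-phenol by O-methylation, selective desilylation and oxidation.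
3. 7-Phenol ⇒ ethynyl ether by cutting C3a–C7a and C6–C7. Furan C2, C3, C4 and C5 become C3a, C4, C5 and C6, the alkyne carbons become C7a and C7, and the furan oxygen ends on C7.
4. Ethynyl ether ⇒ secondary alcohol + trichloroethylene. The alcohol comes from an Evans syn-aldol reaction of a furylacetyl imide with silylated syringaldehyde, which sets C2 and C3. The imide comes from 5-bromofuran-3-carboxylic acid, a Reformatsky zinc reagent and the (R)-benzyl auxiliary.
5. Ring order: the furan and both outer arenes are bought. In the key step the dihydrofuran ring closes first (C3a–C7a) and ring A second (C6–C7).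

Key step: step 12

Remark: benzofuran numbering (O1, C2, C3, C3a, C4–C7, C7a; C9 = CH2OH carbon) is also used for the open-chain atoms that become these positions; 5-bromofuran-3-carboxylic acid and (2-ethoxy-2-oxoethyl)zinc bromide are taken as catalogue compounds.

## Route

Step 1
Reactants: 1 5-bromofuran-3-carboxylic acid
Product: 2 (5-bromofuran-3-yl)methanol
Conditions: BH3·THF, THF, 0 °C → rt; MeOH, then aq. NaHCO3
Reagents that add atoms: none
Why: Borane reduction of a carboxylic acid leaves the furan and the C–Br bond alone, and the bought 2,4-relationship of bromine and carbon substituent fixes the later C3a/C5 pattern, whereas direct lithiation of 3-(oxymethyl)furans favours the α-carbon next to the substituent.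

Step 2
Reactants: 2 (5-bromofuran-3-yl)methanol
Product: 3 [(5-bromofuran-3-yl)methoxy](tert-butyl)dimethylsilane
Conditions: t-BuMe2SiCl, imidazole, CH2Cl2, 0 °C → rt
Reagents that add atoms: tert-butyldimethylsilyl chloride, CC(C)(C)[Si](C)(C)Cl
Why: Imidazole-promoted silylation of an unhindered primary alcohol; TBS withstands the zinc reagent, hydroxide, borohydride, KH and n-BuLi, yet is the most acid-labile silyl group in the route and can be removed alone in step 14.

Step 3
Reactants: 3 [(5-bromofuran-3-yl)methoxy](tert-butyl)dimethylsilane; 4 (2-ethoxy-2-oxoethyl)zinc bromide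
Product: 5 ethyl 2-[4-(tert-butyldimethylsilyloxymethyl)furan-2-yl]acetate
Conditions: Pd2(dba)3 (2 mol %), XPhos (8 mol %), THF, 55 °C
Reagents that add atoms: none
Why: Negishi-type cross-coupling of a Reformatsky reagent (palladium-catalysed α-arylation of a zinc ester enolate): α-bromofurans add readily to zerovalent palladium, the neutral zinc enolate tolerates the silyl ether, and the C–C bond can form only where the bromine sat.

Step 4
Reactants: 5 ethyl 2-[4-(tert-butyldimethylsilyloxymethyl)furan-2-yl]acetate
Product: 6 2-[4-(tert-butyldimethylsilyloxymethyl)furan-2-yl]acetic acid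
Conditions: LiOH, THF/MeOH/H2O, 0 °C → rt; cold dilute HCl to pH 4
Reagents that add atoms: lithium hydroxide, [Li+].[OH-]
Why: Saponification of an unhindered ethyl ester, which an alkyl TBS ether survives, followed by cold acidification only to pH 4 so that furan and silyl ether are spared.

Step 5
Reactants: 6 2-[4-(tert-butyldimethylsilyloxymethyl)furan-2-yl]acetic acid; 7 (R)-4-benzyl-2-oxazolidinone
Product: 9 (R)-4-benzyl-3-{2-[4-(tert-butyldimethylsilyloxymethyl)furan-2-yl]acetyl}oxazolidin-2-one, via mixed pivalic anhydride 8 (not isolated)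
Conditions: t-BuCOCl, Et3N, THF, −20 °C; then LiCl, 7, −20 °C → rt
Reagents that add atoms: none
Why: N-acylation of an oxazolidinone through a mixed pivalic anhydride (LiCl/Et3N variant): the nucleophile attacks the less hindered carbonyl, and no strong base meets the acidic furylacetyl CH2.

Step 6
Reactants: 10 syringaldehyde
Product: 11 3,5-dimethoxy-4-(triisopropylsilyloxy)benzaldehyde
Conditions: i-Pr3SiCl, imidazole, DMAP (cat.), DMF, rt
Reagents that add atoms: triisopropylsilyl chloride, CC(C)[Si](Cl)(C(C)C)C(C)C
Why: Silylation of the phenol; an aryl TIPS ether flanked by two methoxy groups resists alkoxide, n-BuLi and aqueous acid, and falls to fluoride only at the end.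

Step 7
Reactants: 9 (R)-4-benzyl-3-{2-[4-(tert-butyldimethylsilyloxymethyl)furan-2-yl]acetyl}oxazolidin-2-one; 11 3,5-dimethoxy-4-(triisopropylsilyloxy)benzaldehyde
Product: 13 (R)-4-benzyl-3-{(2S,3R)-2-[4-(tert-butyldimethylsilyloxymethyl)furan-2-yl]-3-[3,5-dimethoxy-4-(triisopropylsilyloxy)phenyl]-3-hydroxypropanoyl}oxazolidin-2-one, via dibutylboron enolate 12 (not isolated)
Conditions: n-Bu2BOTf, i-Pr2NEt, CH2Cl2, −78 → 0 °C; 11, −78 → −10 °C; pH 7 buffer, MeOH, 30% H2O2, 0 °C
Reagents that add atoms: none
Why: Evans syn-aldol reaction: soft enolisation gives the (Z)-boron enolate 12, which reacts through a closed chair transition state on the face away from the benzyl group of the (R)-auxiliary, so both centres are set together as (2S,3R), the future C3 (S) and C2 (R), and the syn pair becomes trans once the hydroxyl oxygen and the furyl carbon are tied into one five-membered ring.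

Step 8
Reactants: 13 syn-aldol adduct
Product: 14 (1R,2S)-2-[4-(tert-butyldimethylsilyloxymethyl)furan-2-yl]-1-[3,5-dimethoxy-4-(triisopropylsilyloxy)phenyl]propane-1,3-diol
Conditions: LiBH4, MeOH (2 equiv), THF, 0 °C
Reagents that add atoms: none
Why: Reductive removal of the auxiliary: LiBH4/MeOH attacks the exocyclic imide carbonyl fast enough at 0 °C to outrun retro-aldol cleavage and α-epimerisation, touches neither silyl ethers nor furan, and returns 7.

Step 9
Reactants: 14 (1R,2S)-diol
Product: 15 (1R,2S)-2-[4-(tert-butyldimethylsilyloxymethyl)furan-2-yl]-1-[3,5-dimethoxy-4-(triisopropylsilyloxy)phenyl]-3-(triisopropylsilyloxy)propan-1-ol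
Conditions: i-Pr3SiCl (1.1 equiv), imidazole, CH2Cl2/DMF, 0 °C
Reagents that add atoms: triisopropylsilyl chloride, CC(C)[Si](Cl)(C(C)C)C(C)C
Why: Steric differentiation in silylation: the bulky chloride takes the primary hydroxyl and leaves the flanked secondary benzylic one free, and TIPS is used here instead of TBS because it resists the 1,5 oxygen-to-oxygen silyl shift to the neighbouring alkoxide in step 10.

Step 10
Reactants: 15 (1R,2S)-alcohol; 16 trichloroethylene
Product: 18 (E)-1,2-dichlorovinyl ether of alcohol 15, via potassium alkoxide 17 (not isolated)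
Conditions: KH, THF, 0 °C; then 16, −50 °C → rt
Reagents that add atoms: none
Why: First half of the trichloroethylene route to ynol ethers: base removes HCl from 16 to give dichloroacetylene in the flask, alkoxide 17 adds to it in anti fashion and more 16 protonates the vinyl anion, a sequence established for hindered secondary and benzylic alcohols that never touches the C2–O bond or its configuration.

Step 11
Reactants: 18 (E)-1,2-dichlorovinyl ether
Product: 21 (1R,2S)-ethynyl ether of alcohol 15 (key-step precursor), via chloroethynyl ether 19 (not isolated), via lithium alkoxyacetylide 20 (not isolated)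
Conditions: n-BuLi (2.3 equiv), THF, −78 → −40 °C; H2O, −78 °C; cold work-up, short basic Al2O3 plug at 0 °C, used at once
Reagents that add atoms: none
Why: Second half of the same route: n-BuLi removes the vinylic proton and chloride leaves (β-elimination) to give 19, chlorine–lithium exchange with the second equivalent gives 20 and cold protonation gives the terminal ynol ether, while silyl ethers and furan are inert at −78 °C and any furyllithium would simply be reprotonated.

Step 12
Reactants: 21 (1R,2S)-ethynyl ether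
Product: 23 (2R,3S)-5-(tert-butyldimethylsilyloxymethyl)-2-[3,5-dimethoxy-4-(triisopropylsilyloxy)phenyl]-3-(triisopropylsilyloxymethyl)-2,3-dihydrobenzofuran-7-ol, via oxepine 22 (not isolated)
Conditions: AuCl3 (5 mol %, as MeCN solution), CH2Cl2 (0.02 M), 4 Å MS, Ar, −20 → 0 °C
Reagents that add atoms: none
Why: Proposed new method: AuCl3 binds the electron-rich ethynyl ether, whose ketene-oxonium polarisation makes the oxygen-bearing carbon (future C7a) the electrophile, and furan C2 (future C3a) attacks it in a 5-exo-dig closure that makes the dihydrofuran ring and a catalyst-bound cyclopropyl carbene with its carbene centre on the terminal carbon (future C7). Cleavage of the old furan C2–O bond unfolds this species to a catalyst-bound carbene conjugated with a cis-enal, the aldehyde oxygen adds to the carbene carbon with release of AuCl3 to give oxepine 22, and ring A closes by the disrotatory 6π valence tautomerisation of 22 to the C6–C7 arene oxide, which opens and loses the C7 proton to give the phenol. The closest known reaction type is the gold-catalysed furan–yne phenol synthesis (Hashmi phenol synthesis) of furans with a propargyl-type carbon, nitrogen or oxygen tether; a terminal ethynyl ether of a secondary benzylic alcohol, with the tether oxygen directly on the alkyne, lies outside what that reaction has been shown to do. No stereocentre is created and the bonds C2–O1, C2–C3 and C3–C3a are spectators, so the (1R,2S) pair of 21 should reappear unchanged as the trans-(2R,3S) pair of 23. Three selectivities are needed: bond formation at the oxygen-bearing and not the terminal alkyne carbon, secured by the ynol ether polarity and the five-membered ring size; attack by furan C2 and not C3, secured by the higher nucleophilicity of the α-carbon and the short O1–C2–C3 tether; and opening of the arene oxide at C6–O and not C7–O, secured by O1, because only this opening places the positive charge on C7a next to an oxygen lone pair. High dilution, dry solvent and a temperature at or below 0 °C are meant to hold back intermolecular attack by the free furan C5, hydration to the acetate, ionisation of the benzylic C2–O1 bond and retro-ene loss of ketene.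

Step 13
Reactants: 23 (2R,3S)-dihydrobenzofuran-7-ol
Product: 24 (2R,3S)-5-(tert-butyldimethylsilyloxymethyl)-2-[3,5-dimethoxy-4-(triisopropylsilyloxy)phenyl]-7-methoxy-3-(triisopropylsilyloxymethyl)-2,3-dihydrobenzofuran
Conditions: MeI, K2CO3, dry acetone, rt
Reagents that add atoms: iodomethane, CI
Why: Williamson methylation of the only free phenol; carbonate in dry acetone should not cleave the hindered aryl TIPS ether, so no second phenol is exposed to MeI.

Step 14
Reactants: 24 7-methyl ether
Product: 25 {(2R,3S)-2-[3,5-dimethoxy-4-(triisopropylsilyloxy)phenyl]-7-methoxy-3-(triisopropylsilyloxymethyl)-2,3-dihydrobenzofuran-5-yl}methanol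
Conditions: AcOH/THF/H2O (3:1:1), rt
Reagents that add atoms: none
Why: Acid-catalysed silyl ether hydrolysis follows steric demand, so the unhindered primary TBS ether goes while the β-branched primary TIPS and the acid-resistant aryl TIPS ethers stay, and water as the nucleophile makes any ionisation of the para-alkoxybenzylic alcohol degenerate.

Step 15
Reactants: 25 benzylic alcohol
Product: 26 (2R,3S)-2-[3,5-dimethoxy-4-(triisopropylsilyloxy)phenyl]-7-methoxy-3-(triisopropylsilyloxymethyl)-2,3-dihydrobenzofuran-5-carbaldehyde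
Conditions: MnO2 (activated, excess), CH2Cl2, rt
Reagents that add atoms: none
Why: MnO2 oxidation of an electron-rich benzylic alcohol is neutral, stops at the aldehyde, and leaves silyl ethers and both stereocentres alone.

Step 16
Reactants: 27 methyl 3,5-dihydroxybenzoate
Product: 28 methyl 3,5-bis(tert-butyldimethylsilyloxy)benzoate
Conditions: t-BuMe2SiCl, imidazole, DMF, rt
Reagents that add atoms: tert-butyldimethylsilyl chloride, CC(C)(C)[Si](C)(C)Cl
Why: Silylation of both phenols; aryl TBS ethers survive the next four operations and fall to fluoride in the last step, which methyl ethers could not do beside the three methoxy groups that must stay.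

Step 17
Reactants: 28 methyl 3,5-bis(tert-butyldimethylsilyloxy)benzoate
Product: 29 [3,5-bis(tert-butyldimethylsilyloxy)phenyl]methanol
Conditions: i-Bu2AlH, CH2Cl2, −78 → 0 °C; aq. potassium sodium tartrate
Reagents that add atoms: none
Why: Ester reduction with i-Bu2AlH, an electrophilic hydride that does not attack aryl silyl ethers.

Step 18
Reactants: 29 [3,5-bis(tert-butyldimethylsilyloxy)phenyl]methanol
Product: 30 3,5-bis(tert-butyldimethylsilyloxy)benzyl bromide
Conditions: CBr4, PPh3, CH2Cl2, 0 °C
Reagents that add atoms: carbon tetrabromide, BrC(Br)(Br)Br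
Why: Appel reaction: bromide displaces the alkoxyphosphonium group of a primary benzylic alcohol under neutral conditions that spare the aryl silyl ethers.

Step 19
Reactants: 30 3,5-bis(tert-butyldimethylsilyloxy)benzyl bromide
Product: 31 diethyl [3,5-bis(tert-butyldimethylsilyloxy)benzyl]phosphonate
Conditions: P(OEt)3 (neat), 130 °C
Reagents that add atoms: triethyl phosphite, CCOP(OCC)OCC
Why: Michaelis–Arbuzov reaction: the primary benzylic bromide alkylates phosphorus and bromide dealkylates the phosphonium salt, all under neutral conditions.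

Step 20
Reactants: 26 5-carbaldehyde; 31 diethyl [3,5-bis(tert-butyldimethylsilyloxy)benzyl]phosphonate
Product: 33 tetrasilyl ether of gnetucleistol F with (E)-alkene, via potassium phosphonate carbanion 32 (not isolated)
Conditions: 31, KN(SiMe3)2, THF, −78 → 0 °C; then 26, −78 °C → rt
Reagents that add atoms: none
Why: Horner–Wadsworth–Emmons olefination: the benzylic phosphonate carbanion adds reversibly to the aromatic aldehyde and eliminates through the less crowded trans-oxaphosphetane to give the (E)-stilbene, with no free hydroxyl and no enolisable stereocentre present.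

Step 21
Reactants: 33 tetrasilyl ether
Product: 34 gnetucleistol F
Conditions: Bu4NF, AcOH (1:1), THF, Ar, 0 °C → rt
Reagents that add atoms: none
Why: Fluoride-driven desilylation removes all four silyl groups at once, and acetic acid buffers the phenoxides so that neither air oxidation nor ring opening through a quinone methide can scramble C2.

## Compound list
1 | 5-bromofuran-3-carboxylic acid | OC(=O)c1coc(Br)c1 | starting material
2 | (5-bromofuran-3-yl)methanol | OCc1coc(Br)c1 | intermediate
3 | [(5-bromofuran-3-yl)methoxy](tert-butyl)dimethylsilane | CC(C)(C)[Si](C)(C)OCc1coc(Br)c1 | intermediate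
4 | (2-ethoxy-2-oxoethyl)zinc bromide | CCOC(=O)C[Zn]Br | starting material
5 | ethyl 2-[4-(tert-butyldimethylsilyloxymethyl)furan-2-yl]acetate | CCOC(=O)Cc1cc(CO[Si](C)(C)C(C)(C)C)co1 | intermediate
6 | 2-[4-(tert-butyldimethylsilyloxymethyl)furan-2-yl]acetic acid | OC(=O)Cc1cc(CO[Si](C)(C)C(C)(C)C)co1 | intermediate
7 | (R)-4-benzyl-2-oxazolidinone | O=C1N[C@H](Cc2ccccc2)CO1 | starting material
8 | mixed pivalic anhydride of 6 (not isolated) | CC(C)(C)C(=O)OC(=O)Cc1cc(CO[Si](C)(C)C(C)(C)C)co1 | intermediate
9 | (R)-4-benzyl-3-{2-[4-(tert-butyldimethylsilyloxymethyl)furan-2-yl]acetyl}oxazolidin-2-one | O=C(Cc1cc(CO[Si](C)(C)C(C)(C)C)co1)N2C(=O)OC[C@H]2Cc3ccccc3 | intermediate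
10 | syringaldehyde | COc1cc(C=O)cc(OC)c1O | starting material
11 | 3,5-dimethoxy-4-(triisopropylsilyloxy)benzaldehyde | COc1cc(C=O)cc(OC)c1O[Si](C(C)C)(C(C)C)C(C)C | intermediate
12 | (Z)-dibutylboron enolate of 9 (not isolated) | CCCCB(CCCC)O/C(=C\c1cc(CO[Si](C)(C)C(C)(C)C)co1)N2C(=O)OC[C@H]2Cc3ccccc3 | intermediate
13 | (2S,3R)-syn-aldol adduct on the (R)-auxiliary | COc1cc([C@@H]([C@H](C(=O)N2C(=O)OC[C@H]2Cc3ccccc3)c4cc(CO[Si](C)(C)C(C)(C)C)co4)O)cc(OC)c1O[Si](C(C)C)(C(C)C)C(C)C | intermediate
14 | (1R,2S)-2-furyl-1-arylpropane-1,3-diol | COc1cc([C@@H]([C@H](CO)c2cc(CO[Si](C)(C)C(C)(C)C)co2)O)cc(OC)c1O[Si](C(C)C)(C(C)C)C(C)C | intermediate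
15 | (1R,2S)-alcohol with primary TIPS ether | COc1cc([C@@H]([C@H](CO[Si](C(C)C)(C(C)C)C(C)C)c2cc(CO[Si](C)(C)C(C)(C)C)co2)O)cc(OC)c1O[Si](C(C)C)(C(C)C)C(C)C | intermediate
16 | trichloroethylene | ClC=C(Cl)Cl | starting material
17 | potassium alkoxide of 15 (not isolated) | [K+].COc1cc([C@@H]([C@H](CO[Si](C(C)C)(C(C)C)C(C)C)c2cc(CO[Si](C)(C)C(C)(C)C)co2)[O-])cc(OC)c1O[Si](C(C)C)(C(C)C)C(C)C | intermediate
18 | (E)-1,2-dichlorovinyl ether of 15 | COc1cc([C@@H]([C@H](CO[Si](C(C)C)(C(C)C)C(C)C)c2cc(CO[Si](C)(C)C(C)(C)C)co2)O/C(Cl)=C\Cl)cc(OC)c1O[Si](C(C)C)(C(C)C)C(C)C | intermediate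
19 | chloroethynyl ether of 15 (not isolated) | COc1cc([C@@H]([C@H](CO[Si](C(C)C)(C(C)C)C(C)C)c2cc(CO[Si](C)(C)C(C)(C)C)co2)OC#CCl)cc(OC)c1O[Si](C(C)C)(C(C)C)C(C)C | intermediate
20 | lithium alkoxyacetylide of 15 (not isolated) | COc1cc([C@@H]([C@H](CO[Si](C(C)C)(C(C)C)C(C)C)c2cc(CO[Si](C)(C)C(C)(C)C)co2)OC#C[Li])cc(OC)c1O[Si](C(C)C)(C(C)C)C(C)C | intermediate
21 | (1R,2S)-ethynyl ether of 15, key-step precursor | COc1cc([C@@H]([C@H](CO[Si](C(C)C)(C(C)C)C(C)C)c2cc(CO[Si](C)(C)C(C)(C)C)co2)OC#C)cc(OC)c1O[Si](C(C)C)(C(C)C)C(C)C | intermediate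
22 | dihydrofuran-fused oxepine, oxygen bridging C6 and C7, valence tautomer of the C6–C7 arene oxide (not isolated) | COc1cc([C@@H]2OC3=COC=C(CO[Si](C)(C)C(C)(C)C)C=C3[C@H]2CO[Si](C(C)C)(C(C)C)C(C)C)cc(OC)c1O[Si](C(C)C)(C(C)C)C(C)C | intermediate
23 | (2R,3S)-dihydrobenzofuran-7-ol, key-step product | COc1cc([C@@H]2Oc3c(O)cc(CO[Si](C)(C)C(C)(C)C)cc3[C@H]2CO[Si](C(C)C)(C(C)C)C(C)C)cc(OC)c1O[Si](C(C)C)(C(C)C)C(C)C | intermediate
24 | (2R,3S)-7-methyl ether | COc1cc([C@@H]2Oc3c(OC)cc(CO[Si](C)(C)C(C)(C)C)cc3[C@H]2CO[Si](C(C)C)(C(C)C)C(C)C)cc(OC)c1O[Si](C(C)C)(C(C)C)C(C)C | intermediate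
25 | (2R,3S)-5-hydroxymethyl compound | COc1cc([C@@H]2Oc3c(OC)cc(CO)cc3[C@H]2CO[Si](C(C)C)(C(C)C)C(C)C)cc(OC)c1O[Si](C(C)C)(C(C)C)C(C)C | intermediate
26 | (2R,3S)-5-carbaldehyde | COc1cc([C@@H]2Oc3c(OC)cc(C=O)cc3[C@H]2CO[Si](C(C)C)(C(C)C)C(C)C)cc(OC)c1O[Si](C(C)C)(C(C)C)C(C)C | intermediate
27 | methyl 3,5-dihydroxybenzoate | COC(=O)c1cc(O)cc(O)c1 | starting material
28 | methyl 3,5-bis(tert-butyldimethylsilyloxy)benzoate | COC(=O)c1cc(O[Si](C)(C)C(C)(C)C)cc(O[Si](C)(C)C(C)(C)C)c1 | intermediate
29 | [3,5-bis(tert-butyldimethylsilyloxy)phenyl]methanol | OCc1cc(O[Si](C)(C)C(C)(C)C)cc(O[Si](C)(C)C(C)(C)C)c1 | intermediate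
30 | 3,5-bis(tert-butyldimethylsilyloxy)benzyl bromide | BrCc1cc(O[Si](C)(C)C(C)(C)C)cc(O[Si](C)(C)C(C)(C)C)c1 | intermediate
31 | diethyl [3,5-bis(tert-butyldimethylsilyloxy)benzyl]phosphonate | CCOP(=O)(OCC)Cc1cc(O[Si](C)(C)C(C)(C)C)cc(O[Si](C)(C)C(C)(C)C)c1 | intermediate
32 | potassium carbanion of 31 (not isolated) | [K+].CCOP(=O)(OCC)[CH-]c1cc(O[Si](C)(C)C(C)(C)C)cc(O[Si](C)(C)C(C)(C)C)c1 | intermediate
33 | tetrasilyl ether of gnetucleistol F | COc1cc([C@@H]2Oc3c(OC)cc(/C=C/c4cc(O[Si](C)(C)C(C)(C)C)cc(O[Si](C)(C)C(C)(C)C)c4)cc3[C@H]2CO[Si](C(C)C)(C(C)C)C(C)C)cc(OC)c1O[Si](C(C)C)(C(C)C)C(C)C | intermediate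
34 | gnetucleistol F, (2R,3S) | COc1cc([C@@H]2Oc3c(OC)cc(/C=C/c4cc(O)cc(O)c4)cc3[C@H]2CO)cc(OC)c1O | target

## Step count and risks
Total step count: 21. Longest linear sequence: 16 steps (1–5, 7–15, 20, 21).

**1. Step 12.**
- Risk: the gold-activated ynol ether may ionise at the electron-rich benzylic C2–O1 bond, which would lose the tether or scramble C2.
- Risk: it may be hydrated by traces of water, be attacked by the free C5 of a second furan, or close at furan C3 instead of C2.
- Fallback (known chemistry): ring A is bought instead of built, and the dihydrofuran ring is closed by the acid-catalysed phenylcoumaran cyclisation. The fallback sets out from zinc reagent 4, auxiliary 7 and aldehyde 11 and comes back at alcohol 25.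
- Commercial methyl 4-hydroxy-3-iodo-5-methoxybenzoate is benzylated (BnBr, K2CO3, DMF) to methyl 4-(benzyloxy)-3-iodo-5-methoxybenzoate F1. This is coupled with 4 as in step 3 to arylacetate diester F2.
- F2 is saponified only at the aliphatic ester (LiOH, one equivalent, 0 °C) to arylacetic acid F3, which is joined to 7 as in step 5 to give arylacetyl imide F4.
- The Evans syn-aldol reaction with 11 as in step 7 should give syn-aldol adduct F5. LiBH4 at 0 °C reduces the imide faster than the electron-rich benzoate and should give ester diol F6.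
- i-Pr3SiCl then gives primary TIPS ether F7, and hydrogenolysis (H2, Pd on carbon, EtOAc) frees phenol F8.
- Catalytic camphorsulfonic acid in CH2Cl2 ionises the benzylic alcohol, and the phenol oxygen traps the cation anti to the C3 substituent. This should give trans-dihydrobenzofuran ester F9 with C2 set by C3. i-Bu2AlH reduces F9 to 25.

**2. Step 11.**
- Risk: the secondary benzylic ethynyl ether may be lost during isolation by retro-ene elimination of ketene, by a [3,3] shift into the electron-rich aryl ring, or by hydration on the adsorbent.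
- Fallback: the alkyne is parked as a silyl-capped, storable derivative. The fallback sets out from lithium acetylide 20 and comes back at 21.
- 20 is quenched with Me3SiCl instead of water to give C-trimethylsilyl ynol ether F10, which can be chromatographed and kept cold.
- Just before step 12 the C–Si bond is cleaved with K2CO3 in MeOH at 0 °C, and the cold extract of 21 is used without concentration to dryness.

**3. Step 10.**
- Risk: the hindered potassium alkoxide may add too slowly, so that silyl migration to the alkoxide or base-induced decomposition competes.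
- Fallback: no alkoxide is formed at all. The fallback sets out from alcohol 15 and comes back at chloroethynyl ether 19.
- 15 is formylated (acetic formic anhydride, pyridine, 0 °C) to formate ester F11.
- The formyl C=O is dichloromethylenated with PPh3/CCl4 (THF, 60 °C, Wittig-type olefination of a formate) to 2,2-dichlorovinyl ether F12.
- n-BuLi under the conditions of step 11 removes HCl to give 19 and then 20.

## Further compounds
F1 | step 12 | methyl 4-(benzyloxy)-3-iodo-5-methoxybenzoate | COC(=O)c1cc(I)c(OCc2ccccc2)c(OC)c1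
F2 | step 12 | arylacetate diester, methyl 4-(benzyloxy)-3-(2-ethoxy-2-oxoethyl)-5-methoxybenzoate | CCOC(=O)Cc1cc(C(=O)OC)cc(OC)c1OCc2ccccc2
F3 | step 12 | arylacetic acid, 2-[2-(benzyloxy)-3-methoxy-5-(methoxycarbonyl)phenyl]acetic acid | OC(=O)Cc1cc(C(=O)OC)cc(OC)c1OCc2ccccc2
F4 | step 12 | arylacetyl imide of (R)-4-benzyl-2-oxazolidinone | O=C(Cc1cc(C(=O)OC)cc(OC)c1OCc2ccccc2)N3C(=O)OC[C@H]3Cc4ccccc4
F5 | step 12 | syn-aldol adduct of F4 with 11 | COc1cc([C@@H]([C@H](C(=O)N2C(=O)OC[C@H]2Cc3ccccc3)c4cc(C(=O)OC)cc(OC)c4OCc5ccccc5)O)cc(OC)c1O[Si](C(C)C)(C(C)C)C(C)C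
F6 | step 12 | ester diol | COc1cc([C@@H]([C@H](CO)c2cc(C(=O)OC)cc(OC)c2OCc3ccccc3)O)cc(OC)c1O[Si](C(C)C)(C(C)C)C(C)C
F7 | step 12 | primary TIPS ether of F6 | COc1cc([C@@H]([C@H](CO[Si](C(C)C)(C(C)C)C(C)C)c2cc(C(=O)OC)cc(OC)c2OCc3ccccc3)O)cc(OC)c1O[Si](C(C)C)(C(C)C)C(C)C
F8 | step 12 | phenol from debenzylation of F7 | COc1cc([C@@H]([C@H](CO[Si](C(C)C)(C(C)C)C(C)C)c2cc(C(=O)OC)cc(OC)c2O)O)cc(OC)c1O[Si](C(C)C)(C(C)C)C(C)C
F9 | step 12 | trans-dihydrobenzofuran ester, methyl (2R,3S)-5-carboxylate | COc1cc([C@@H]2Oc3c(OC)cc(C(=O)OC)cc3[C@H]2CO[Si](C(C)C)(C(C)C)C(C)C)cc(OC)c1O[Si](C(C)C)(C(C)C)C(C)C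
F10 | step 11 | C-trimethylsilyl ynol ether of 15 | COc1cc([C@@H]([C@H](CO[Si](C(C)C)(C(C)C)C(C)C)c2cc(CO[Si](C)(C)C(C)(C)C)co2)OC#C[Si](C)(C)C)cc(OC)c1O[Si](C(C)C)(C(C)C)C(C)C
F11 | step 10 | formate ester of 15 | COc1cc([C@@H]([C@H](CO[Si](C(C)C)(C(C)C)C(C)C)c2cc(CO[Si](C)(C)C(C)(C)C)co2)OC=O)cc(OC)c1O[Si](C(C)C)(C(C)C)C(C)C
F12 | step 10 | 2,2-dichlorovinyl ether of 15 | COc1cc([C@@H]([C@H](CO[Si](C(C)C)(C(C)C)C(C)C)c2cc(CO[Si](C)(C)C(C)(C)C)co2)OC=C(Cl)Cl)cc(OC)c1O[Si](C(C)C)(C(C)C)C(C)C
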